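Numbering the lactone O1, C2(=O), C3, C4, C5, with C7 the benzylic CH2 on C3 (ring A) and C8 the ketone carbon on C4 (ring B): rings A and B are identical guaiacyl units, and C7/C8, like C2/C5, differ only in oxidation level. The skeleton is therefore a twofold-symmetric (2R,3R)-2,3-dibenzylsuccinic acid. The key step, a DDQ benzylic hydride abstraction on the bis(benzyl ether) diacid 10, puts oxygen on C8 as a temporary γ-lactone. The same operation tells the two carboxyls apart: the lactonised one becomes C2, the free one is reduced to C5. Translactonisation, oxidation and debenzylation finish the synthesis.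

Key step: step 5

Remark: the C8 configuration drawn for 12–14 (aryl trans to its ring neighbour in 12) is the expected one; either epimer would serve, since C8 ends as a carbonyl.

Step 1
Reactants: 1 dihydroferulic acid
Product: 3 3-(4-benzyloxy-3-methoxyphenyl)propanoic acid, via dibenzylated ester 2 (not isolated)
Conditions: BnBr (2.3 equiv), K2CO3, DMF, 60 °C; then NaOH aq, MeOH, 60 °C; HCl to pH 2
Reagents that add atoms: benzyl bromide, BrCc1ccccc1; sodium hydroxide, [Na+].[OH-]
Why: Williamson O-alkylation benzylates phenoxide and carboxylate alike, and saponification of the benzyl ester in the same pot returns the acid while the aryl benzyl ether is inert to hydroxide; no stereocentre is involved.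

Step 2
Reactants: 3 3-(4-benzyloxy-3-methoxyphenyl)propanoic acid; 4 (S)-4-benzyloxazolidin-2-one
Product: 6 (S)-4-benzyl-3-[3-(4-benzyloxy-3-methoxyphenyl)propanoyl]oxazolidin-2-one, via mixed pivalic anhydride 5 (not isolated)
Conditions: PivCl, Et3N, THF, −20 °C; then LiCl, 4, −20 °C to rt
Reagents that add atoms: none
Why: N-acylation of the oxazolidinone through the mixed pivalic anhydride (LiCl/Et3N activation) should be selective for the arylpropanoyl carbonyl because the pivaloyl carbonyl is shielded by its tert-butyl group.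

Step 3
Reactants: 6 (S)-4-benzyl-3-[3-(4-benzyloxy-3-methoxyphenyl)propanoyl]oxazolidin-2-one (two molecules)
Product: 8 (2R,3R)-2,3-bis(4-benzyloxy-3-methoxybenzyl)-1,4-bis[(S)-4-benzyl-2-oxooxazolidin-3-yl]butane-1,4-dione, via lithium Z-enolate 7 (not isolated)
Conditions: LiN(iPr)2 (1.1 equiv), THF, −78 °C; then CuCl2 (1.1 equiv, divalent copper) in DMF, −78 °C to rt
Reagents that add atoms: none
Why: Oxidative enolate homocoupling, a reaction established for 3-(3-arylpropanoyl)oxazolidinones: CuCl2 oxidises the chelated Z-enolate to an α-acyl radical and each partner forms the new C–C bond on the face away from the 4-benzyl group of its (S)-auxiliary, the same facial sense as an Evans alkylation, which sets both new stereocentres R (the future C3 and C4).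

Step 4
Reactants: 8 (2R,3R)-bis-imide
Product: 10 (2R,3R)-2,3-bis(4-benzyloxy-3-methoxybenzyl)succinic acid, via diperoxy acid 9 (not isolated)
Conditions: LiOH, 30% H2O2, THF/H2O, 0 °C; Na2SO3 aq; then HCl to pH 2
Reagents that add atoms: hydrogen peroxide, OO
Why: Hydroperoxide cleavage of N-acyloxazolidinones: the small, highly nucleophilic LiOOH attacks the exocyclic carbonyl even of α-branched imides at 0 °C without epimerising the α-centres, sulfite reduces the peracid 9, and auxiliary 4 is recovered.

Step 5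
Reactants: 10 (2R,3R)-2,3-bis(4-benzyloxy-3-methoxybenzyl)succinic acid
Product: 12 (2S,3S,4R)-2-(4-benzyloxy-3-methoxyphenyl)-4-(4-benzyloxy-3-methoxybenzyl)-5-oxotetrahydrofuran-3-carboxylic acid, via benzylic cation 11 (not isolated)
Conditions: DDQ (0.9 equiv, slow addition), 1,4-dioxane/CH2Cl2, 4 Å molecular sieves, rt to 40 °C
Reagents that add atoms: none
Why: Hydride transfer from one benzylic methylene (the future C8) to DDQ, inside the donor–acceptor complex of the quinone and the electron-rich ring B, should give the para-alkoxy-stabilised cation 11, which is captured by the carboxyl on the other succinate carbon, γ to the cationic centre, to form the C8–O bond. The closest known reaction type is the DDQ-mediated oxidative benzylic C–H lactonisation of 4-(4-alkoxyaryl)butanoic acids, together with the DDQ cyclisation of dibenzylbutanediols to 7,9'-epoxylignans. The single ring closes in a 5-exo mode by attack of the carboxyl oxygen on the planar cation; the carboxyl on the adjacent carbon could only give a strained 4-membered lactone and stays free. The new stereocentre at C8 is governed by the neighbouring carboxyl-bearing carbon, the aryl group taking the face trans to that carboxyl, while the succinate centres are untouched and their R,R relationship places benzyl and carboxyl cis on the new ring. Site selectivity needs no control because the twofold axis of 10 renders both benzylic methylenes and both carboxyls equivalent, and the ArO–CH2Ph methylenes, lacking a donor-substituted ring, are oxidised far more slowly. The selectivity that must be enforced is mono- over double oxidation, secured by sub-stoichiometric DDQ in an acid-free medium, with the neutral bislactone removed by bicarbonate extraction and unreacted 10 recycled.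

Step 6
Reactants: 12 lactone acid
Product: 14 (3R,4R)-3-(4-benzyloxy-3-methoxybenzyl)-4-[(S)-(4-benzyloxy-3-methoxyphenyl)(hydroxy)methyl]dihydrofuran-2(3H)-one, via hydroxymethyl lactone 13 (not isolated)
Conditions: BH3·SMe2, THF, 0 °C to rt; MeOH quench, concentrate; then K2CO3 (cat.), MeOH, rt; dilute HCl work-up
Reagents that add atoms: none
Why: Chemoselective borane reduction takes the free acid through its acyloxyborane far faster than the lactone, and methoxide-catalysed translactonisation (intramolecular transesterification) then moves the acyl group from the secondary benzylic C8 oxygen to the new primary C5 oxygen, trading a cis-trisubstituted ring for the less strained 3,4-trans lactone; no stereocentre is made, C4 is not enolisable at this stage and any equilibration at C3 also drains to the trans isomer.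

Step 7
Reactants: 14 trans hydroxy lactone
Product: 15 (3R,4R)-4-(4-benzyloxy-3-methoxybenzoyl)-3-(4-benzyloxy-3-methoxybenzyl)dihydrofuran-2(3H)-one
Conditions: Dess–Martin periodinane, CH2Cl2, 0 °C to rt
Reagents that add atoms: none
Why: Dess–Martin oxidation converts the secondary benzylic alcohol into the aryl ketone under non-basic conditions, so the newly enolisable C4–H (α to the ketone, with the lactone oxygen β to it) should be neither epimerised nor lost by elimination.

Step 8
Reactants: 15 bis(benzyl ether) keto lactone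
Product: 16 (3R,4R)-4-(4-hydroxy-3-methoxybenzoyl)-3-(4-hydroxy-3-methoxybenzyl)dihydrofuran-2(3H)-one
Conditions: H2 (1 atm), Pd/C (10%, zerovalent palladium on carbon), EtOAc, rt, stopped at consumption of 15
Reagents that add atoms: none
Why: Catalytic hydrogenolysis cleaves the two aryl benzyl ethers much faster than it reduces a conjugated aryl ketone under neutral conditions at 1 atm, the lactone and methyl ethers are inert, and the neutral medium leaves C3 and C4 untouched.

Compound list
1 | dihydroferulic acid, 3-(4-hydroxy-3-methoxyphenyl)propanoic acid | COc1cc(CCC(=O)O)ccc1O | starting material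
2 | benzyl 3-(4-benzyloxy-3-methoxyphenyl)propanoate | COc1cc(CCC(=O)OCc2ccccc2)ccc1OCc1ccccc1 | intermediate
3 | 3-(4-benzyloxy-3-methoxyphenyl)propanoic acid | COc1cc(CCC(=O)O)ccc1OCc1ccccc1 | intermediate
4 | (S)-4-benzyloxazolidin-2-one | O=C1N[C@@H](Cc2ccccc2)CO1 | starting material
5 | 3-(4-benzyloxy-3-methoxyphenyl)propanoic pivalic anhydride | COc1cc(CCC(=O)OC(=O)C(C)(C)C)ccc1OCc1ccccc1 | intermediate
6 | (S)-4-benzyl-3-[3-(4-benzyloxy-3-methoxyphenyl)propanoyl]oxazolidin-2-one | COc1cc(CCC(=O)N2[C@@H](Cc3ccccc3)COC2=O)ccc1OCc1ccccc1 | intermediate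
7 | lithium (Z)-enolate of 6 | COc1cc(C/C=C(\[O-])N2[C@@H](Cc3ccccc3)COC2=O)ccc1OCc1ccccc1.[Li+] | intermediate
8 | (2R,3R)-2,3-bis(4-benzyloxy-3-methoxybenzyl)-1,4-bis[(S)-4-benzyl-2-oxooxazolidin-3-yl]butane-1,4-dione | COc1cc(C[C@@H](C(=O)N2[C@@H](Cc3ccccc3)COC2=O)[C@H](C(=O)N2[C@@H](Cc3ccccc3)COC2=O)Cc2ccc(OCc3ccccc3)c(OC)c2)ccc1OCc1ccccc1 | intermediate
9 | (2R,3R)-2,3-bis(4-benzyloxy-3-methoxybenzyl)butanediperoxoic acid | COc1cc(C[C@@H](C(=O)OO)[C@H](C(=O)OO)Cc2ccc(OCc3ccccc3)c(OC)c2)ccc1OCc1ccccc1 | intermediate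
10 | (2R,3R)-2,3-bis(4-benzyloxy-3-methoxybenzyl)succinic acid (key-step precursor) | COc1cc(C[C@@H](C(=O)O)[C@H](C(=O)O)Cc2ccc(OCc3ccccc3)c(OC)c2)ccc1OCc1ccccc1 | intermediate
11 | benzylic cation of 10, positive charge on the future C8 | COc1cc(C[C@@H](C(=O)O)[C@H](C(=O)O)[CH+]c2ccc(OCc3ccccc3)c(OC)c2)ccc1OCc1ccccc1 | intermediate
12 | (2S,3S,4R)-2-(4-benzyloxy-3-methoxyphenyl)-4-(4-benzyloxy-3-methoxybenzyl)-5-oxotetrahydrofuran-3-carboxylic acid (key-step product; lactone oxygen on C8, aryl trans to carboxyl, carboxyl cis to benzyl) | COc1cc(C[C@H]2C(=O)O[C@H](c3ccc(OCc4ccccc4)c(OC)c3)[C@H]2C(=O)O)ccc1OCc1ccccc1 | intermediate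
13 | (3R,4R,5S)-5-(4-benzyloxy-3-methoxyphenyl)-3-(4-benzyloxy-3-methoxybenzyl)-4-(hydroxymethyl)dihydrofuran-2(3H)-one | COc1cc(C[C@H]2C(=O)O[C@H](c3ccc(OCc4ccccc4)c(OC)c3)[C@H]2CO)ccc1OCc1ccccc1 | intermediate
14 | (3R,4R)-3-(4-benzyloxy-3-methoxybenzyl)-4-[(S)-(4-benzyloxy-3-methoxyphenyl)(hydroxy)methyl]dihydrofuran-2(3H)-one | COc1cc(C[C@H]2C(=O)OC[C@@H]2[C@H](O)c2ccc(OCc3ccccc3)c(OC)c2)ccc1OCc1ccccc1 | intermediate
15 | (3R,4R)-4-(4-benzyloxy-3-methoxybenzoyl)-3-(4-benzyloxy-3-methoxybenzyl)dihydrofuran-2(3H)-one | COc1cc(C[C@H]2C(=O)OC[C@@H]2C(=O)c2ccc(OCc3ccccc3)c(OC)c2)ccc1OCc1ccccc1 | intermediate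
16 | (3R,4R)-4-(4-hydroxy-3-methoxybenzoyl)-3-(4-hydroxy-3-methoxybenzyl)dihydrofuran-2(3H)-one | COc1cc(C[C@H]2C(=O)OC[C@@H]2C(=O)c2ccc(O)c(OC)c2)ccc1O | target

Total step count: 8. Longest linear sequence: 8 steps (1 to 16).

Steps most likely to fail

Step 5. The second benzylic methylene of 12 is as reactive as the first, so over-oxidation to the cis-fused bislactone should compete statistically. The cation may also be captured by ring A in a Friedel–Crafts closure to an aryltetralin. Fallback: the C8 oxygen is installed by an aldol reaction instead of C–H oxidation. It sets out from oxazolidinone 4 and rejoins the route at 14.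
- Lithiated 4 (n-BuLi, THF, −78 °C) is acylated with methyl 4-chloro-4-oxobutanoate to give methyl 4-[(S)-4-benzyl-2-oxooxazolidin-3-yl]-4-oxobutanoate F1.
- Its dibutylboron enolate (Bu2BOTf, iPr2NEt, CH2Cl2, −78 to 0 °C) should add to 4-benzyloxy-3-methoxybenzaldehyde in an Evans syn aldol reaction to give methyl (3S,4S)-3-[(S)-4-benzyl-2-oxooxazolidine-3-carbonyl]-4-(4-benzyloxy-3-methoxyphenyl)-4-hydroxybutanoate F2.
- F2 should lactonise onto its methyl ester to give the trans lactone imide (S)-4-benzyl-3-[(2S,3S)-2-(4-benzyloxy-3-methoxyphenyl)-5-oxotetrahydrofuran-3-carbonyl]oxazolidin-2-one F3.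
- LiOH/H2O2 cleavage gives (2S,3S)-2-(4-benzyloxy-3-methoxyphenyl)-5-oxotetrahydrofuran-3-carboxylic acid F4.
- Its dianion (NaN(SiMe3)2, 2.2 equiv, THF, −78 °C) should be benzylated by 4-benzyloxy-3-methoxybenzyl bromide trans to the carboxylate, giving (2S,3S,4S)-2-(4-benzyloxy-3-methoxyphenyl)-4-(4-benzyloxy-3-methoxybenzyl)-5-oxotetrahydrofuran-3-carboxylic acid F5, the C4 epimer of 12.
- Borane reduction as in step 6 gives (3S,4R,5S)-5-(4-benzyloxy-3-methoxyphenyl)-3-(4-benzyloxy-3-methoxybenzyl)-4-(hydroxymethyl)dihydrofuran-2(3H)-one F6.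
- NaOMe in MeOH should translactonise F6 to the cis lactone (3S,4R)-3-(4-benzyloxy-3-methoxybenzyl)-4-[(S)-(4-benzyloxy-3-methoxyphenyl)(hydroxy)methyl]dihydrofuran-2(3H)-one F7, whose C3 centre equilibrates under the same base to the trans lactone 14.

Step 3. The radical dimerisation may stall at low conversion, or facial control may erode and give the meso-type dimer. Fallback: auxiliary control is replaced by coupling of the achiral dianion followed by resolution. It sets out from acid 3 and rejoins at 10, making steps 2–4 unnecessary.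
- The dianion of 3 (LiN(iPr)2, 2.2 equiv, THF) is coupled with I2 (0.5 equiv). This should give the threo diacid as a racemate, that is 10 together with its enantiomer (2S,3S)-2,3-bis(4-benzyloxy-3-methoxybenzyl)succinic acid F8, alongside meso-(2R,3S)-2,3-bis(4-benzyloxy-3-methoxybenzyl)succinic acid F9.
- F9 is removed by crystallisation.
- The racemate is resolved by fractional crystallisation of bis(1-phenylethylammonium) (2R,3R)-2,3-bis(4-benzyloxy-3-methoxybenzyl)succinate F10 (amine enantiomer chosen to crystallise the 2R,3R salt); another chiral base is screened should this pair not discriminate.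
- Acidification of F10 returns 10.

Step 8. Hydrogenation may run on from the benzyl ethers to the aryl ketone (carbinol, then methylene), or C4 may epimerise on the catalyst. Fallback: the last two operations are reordered so that no ketone meets hydrogen. It sets out from alcohol 14 and arrives directly at 16.
- Hydrogenolysis of 14 (H2, Pd/C, EtOAc, neutral, rt) should give (3R,4R)-3-(4-hydroxy-3-methoxybenzyl)-4-[(S)-hydroxy(4-hydroxy-3-methoxyphenyl)methyl]dihydrofuran-2(3H)-one F11, the benzylic alcohol surviving in the absence of acid.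
- DDQ (1.0 equiv, 1,4-dioxane, rt) should then oxidise the p-hydroxybenzylic alcohol selectively to the ketone, a known reaction of phenolic benzylic alcohols, giving 16.

Further compounds
F1 | step 5 | methyl 4-[(S)-4-benzyl-2-oxooxazolidin-3-yl]-4-oxobutanoate | COC(=O)CCC(=O)N1[C@@H](Cc2ccccc2)COC1=O
F2 | step 5 | methyl (3S,4S)-3-[(S)-4-benzyl-2-oxooxazolidine-3-carbonyl]-4-(4-benzyloxy-3-methoxyphenyl)-4-hydroxybutanoate | COC(=O)C[C@H](C(=O)N1[C@@H](Cc2ccccc2)COC1=O)[C@H](O)c1ccc(OCc2ccccc2)c(OC)c1
F3 | step 5 | (S)-4-benzyl-3-[(2S,3S)-2-(4-benzyloxy-3-methoxyphenyl)-5-oxotetrahydrofuran-3-carbonyl]oxazolidin-2-one | O=C1C[C@H](C(=O)N2[C@@H](Cc3ccccc3)COC2=O)[C@@H](c2ccc(OCc3ccccc3)c(OC)c2)O1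
F4 | step 5 | (2S,3S)-2-(4-benzyloxy-3-methoxyphenyl)-5-oxotetrahydrofuran-3-carboxylic acid | O=C1C[C@H](C(=O)O)[C@@H](c2ccc(OCc3ccccc3)c(OC)c2)O1
F5 | step 5 | (2S,3S,4S)-2-(4-benzyloxy-3-methoxyphenyl)-4-(4-benzyloxy-3-methoxybenzyl)-5-oxotetrahydrofuran-3-carboxylic acid | COc1cc(C[C@@H]2C(=O)O[C@H](c3ccc(OCc4ccccc4)c(OC)c3)[C@H]2C(=O)O)ccc1OCc1ccccc1
F6 | step 5 | (3S,4R,5S)-5-(4-benzyloxy-3-methoxyphenyl)-3-(4-benzyloxy-3-methoxybenzyl)-4-(hydroxymethyl)dihydrofuran-2(3H)-one | COc1cc(C[C@@H]2C(=O)O[C@H](c3ccc(OCc4ccccc4)c(OC)c3)[C@H]2CO)ccc1OCc1ccccc1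
F7 | step 5 | (3S,4R)-3-(4-benzyloxy-3-methoxybenzyl)-4-[(S)-(4-benzyloxy-3-methoxyphenyl)(hydroxy)methyl]dihydrofuran-2(3H)-one | COc1cc(C[C@@H]2C(=O)OC[C@@H]2[C@H](O)c2ccc(OCc3ccccc3)c(OC)c2)ccc1OCc1ccccc1
F8 | step 3 | (2S,3S)-2,3-bis(4-benzyloxy-3-methoxybenzyl)succinic acid | COc1cc(C[C@H](C(=O)O)[C@@H](C(=O)O)Cc2ccc(OCc3ccccc3)c(OC)c2)ccc1OCc1ccccc1
F9 | step 3 | meso-(2R,3S)-2,3-bis(4-benzyloxy-3-methoxybenzyl)succinic acid | COc1cc(C[C@@H](C(=O)O)[C@@H](C(=O)O)Cc2ccc(OCc3ccccc3)c(OC)c2)ccc1OCc1ccccc1
F10 | step 3 | bis(1-phenylethylammonium) (2R,3R)-2,3-bis(4-benzyloxy-3-methoxybenzyl)succinate (one amine enantiomer, whose configuration the SMILES omits) | COc1cc(C[C@@H](C(=O)[O-])[C@H](C(=O)[O-])Cc2ccc(OCc3ccccc3)c(OC)c2)ccc1OCc1ccccc1.CC([NH3+])c1ccccc1.CC([NH3+])c1ccccc1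
F11 | step 8 | (3R,4R)-3-(4-hydroxy-3-methoxybenzyl)-4-[(S)-hydroxy(4-hydroxy-3-methoxyphenyl)methyl]dihydrofuran-2(3H)-one | COc1cc(C[C@H]2C(=O)OC[C@@H]2[C@H](O)c2ccc(O)c(OC)c2)ccc1O
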